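## Analysis of the target

Pestaphilone D (26) is a 7,8-dihydro-6H-isochromen-6-one. Ring A is a 4-alkylidene-4H-pyran (O2, C1, C3, C4, C4a, C8a); ring B is a carbocycle (C4a, C5, C6, C7, C8, C8a) with the C6 ketone, the C4a=C5 alkene, a methyl-bearing tertiary carbinol at C7 and a secondary carbinol at C8. C3 carries a side chain, numbered here C9 to C15: a trisubstituted epoxide (quaternary C9 with a methyl group, and C10), an (E)-trisubstituted alkene C11=C12, a methyl-bearing centre C13, a carbinol C14 and the terminal methyl C15. The six stereocentres form three pairs, 7S,8R (trans-diol), 9R,10S (trans-epoxide) and 13R,14S (anti), which are insulated from one another by sp2 carbons, so each pair has to be set by a reagent and the parts joined convergently. The vinyl epoxide lies between the electron-rich pyran and the C11=C12 alkene and ionises readily with acid; the cross-conjugated vinylogous pyranone is open to nucleophiles at C1; the C8 carbinol is allylic to the C8a=C1–O2 enol ether and β to the C6 ketone; the C6/C7 α-ketol can rearrange under base. The main difficulty is ring B: it is not aromatic, and its two adjacent oxygenated centres sit in a nearly flat ring in which an enolate at C8 with an oxygen at C7 collapses to a quinone. The strategy rests on the fact that ring B is 2,5-dimethyl-1,4-benzoquinone (1) atom for atom: C6 and C8a are the carbonyl carbons, C7 and C4a the methyl-bearing carbons (the C4a methyl is C4 of ring A), C5 and C8 the CH groups, and the trans-7,8-diol is the anti-opening product of a cis C7–C8 epoxide.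

## Retrosynthetic reasoning

**26 from 25.** The three hydroxyl groups are carried as triethylsilyl ethers in 25 and released together at the very end by buffered fluoride. No acid then touches the vinyl epoxide or the C8 carbinol.

**25 from 23 (C3=C4).** The C3=C4 double bond is removed to give the 3,4-dihydro compound 23, in which C3 is an sp3 ether carbon. This lets C3 arrive as an aldehyde carbon. Forward, 23 is enolised towards C4 to the 2H-pyran dienol ether 24, and a quinone oxidant abstracts the C3 hydride, which is allylic and α to O2.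

**23 from 9 and 21 (O2–C1 and C3–C4).** Both remaining bonds of ring A are cut in a retro-hetero-Diels–Alder sense, through adduct 22. The cut separates ring B from the side chain exactly between two stereochemical pairs. The diene C4=C4a–C8a=C1 of 9 is held s-cis on ring B, its C4 terminus is the former quinone methyl group, and aldehyde 21 has no α-hydrogen and cannot epimerise. An acid-level side chain would give C3 at the right oxidation level, but it would need a strong-base acylation next to the C8 leaving group.

**9 from 5 by way of 8 and 7 (C8a–C1).** A direct carbonyl olefination of 5 would have to choose between two hindered ketones. It would also use a basic ylide on a compound whose C8 enolate expels the C7 oxygen. The two carbonyls are therefore told apart by mechanism. Hydride can only add to C5, the single unsubstituted alkene carbon, which gives the C8a enolate 6 specifically. Its triflate 7 is formylated to 8, and twofold enolisation gives 9.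

**5 from 3 by way of 4 (C8–O).** The trans-diol comes from the cis-epoxide by attack of an oxygen nucleophile at the secondary carbon C8 with inversion, with the C7–O bond kept. This is done before C1 is attached, because afterwards C8 is allylic to an enol ether and would open by an ionising path. It is also done before the side chain, with its own epoxide, is present.

**3 from 1 and 2 (key step).** The two C–O bonds of the epoxide and both ring B stereocentres are traced back to the achiral quinone 1 and hydroperoxide 2. One catalyst-controlled face selection is needed, and no ketone has to be reduced.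

**21 from 19 by way of 20.** The side-chain epoxide is the Sharpless epoxide of the (2E,4E)-dienol 19, and the epoxy alcohol 20 is oxidised to the aldehyde. The allylic hydroxyl later becomes the aldehyde that is consumed in ring A, so the directing group is not wasted.

**19 from 14 by way of 16 and 18.** The two E-trisubstituted alkenes are cut by two Wittig reactions with the stabilised ylides 15 and 17. These deliver the E geometry and the two methyl branches.

**14 from 10 by way of 12 and 13.** The anti C13/C14 pair comes from commercial 10 by α-methylation of its dianion 11, followed by silylation and partial reduction.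

## Alternatives that were turned down

**Alternative 1:** Ring B is closed last, at C8–C8a. The alkenyl iodide A1 (iodine on C8a, aldehyde at C8) is treated with divalent chromium and a catalytic nickel salt, and the alkenylchromium species adds to the aldehyde to give A2.
- For: the coupling is mild and selective for aldehydes. Ring A and the side chain are complete before the closure, so no dehydrogenation is needed next to the epoxide. On that point it is stronger than the chosen route.
- Against: A1 must contain C7 as an acyclic quaternary α-silyloxy centre flanked by a ketone and an aldehyde. That unit is prone to deformylation and needs its own asymmetric synthesis. The C8 configuration would depend on 1,2-induction from C7, where the non-chelated and the chelated models point to opposite faces. The one-electron reductant can also attack the vinyl epoxide and the α-oxygenated ketone, and A1 is long to make.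
- Comparison: the chosen route makes C7 and C8 together from a commodity quinone in one catalytic step, with the trans relationship fixed by an SN2 inversion. It pays with one late oxidation.

**Alternative 2:** The pyran is closed by a vinylogous Baker–Venkataraman acyl transfer. In the enol ester A3 a lithium amide removes a proton from the C4 methyl group, C4 attacks the ester carbonyl (C3–C4), and acid work-up recloses O2–C3 with loss of water to give A4, which is identical with 25.
- For: C3 arrives at the correct oxidation level, so the dehydrogenation of the chosen route is avoided; this is a real advantage. The C–C bond formation is intramolecular and its regiochemistry is certain.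
- Against: it does not say where the ring B stereocentres come from and would still need a building block such as 8. O-acylation of that vinylogous acid with a hindered α-quaternary acyl group can go to either oxygen. The dienolate made with strong base has carbanion character next to the C8 silyloxy group (β-elimination). The final dehydration needs acid next to the vinyl epoxide.
- Comparison: the chosen route joins the fragments by a catalysed cycloaddition and a buffered oxidation, at the cost of one redox step.

**Alternative 3:** Ring B is closed at C6–C7 by a carbene-catalysed crossed benzoin reaction. In the keto aldehyde A5 a chiral triazolylidene carbene turns the C6 aldehyde into an acyl-anion equivalent that adds to the C7 methyl ketone, while C8 epimerises, to give A6.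
- For: the tertiary carbinol is made by catalytic asymmetric C–C bond formation, and one catalyst would in principle control both centres. Intramolecular aldehyde–ketone benzoin closures to six-membered α-ketols are known.
- Against: the C6 aldehyde is the end of a push-pull vinylogous formate. It is a poor electrophile for the carbene and, as an enal, is diverted to homoenolate and redox pathways. The carbene can also add to C1. The dynamic resolution needs C8 to epimerise faster than the ring closes, and the catalyst must pick one of four stereoisomers, the trans one included. A5 carries the acid- and base-labile epoxide through all of this.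
- Comparison: the chosen route sets both centres on a small, robust molecule, and the trans relationship follows from mechanism, not from catalyst discrimination.

Key step: step 1

Assumption: the quinidine-derived ammonium salt is taken to deliver the (1S,6R)-epoxide 3; if the sense of induction is the opposite, the pseudoenantiomeric quinine-derived salt is used with no other change.

## Route

Step 1
Reactants: 1 2,5-dimethyl-1,4-benzoquinone; 2 tert-butyl hydroperoxide
Product: 3 (1S,6R)-1,4-dimethyl-7-oxabicyclo[4.1.0]hept-3-ene-2,5-dione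
Conditions: 2 (1.05 equiv), O(9)-benzyl-N-(9-anthracenylmethyl)quinidinium bromide (10 mol%), aq NaOH (1 M, 0.2 equiv), toluene, −20 °C
Reagents that add atoms: tert-butyl hydroperoxide (2), CC(C)(C)OO
Why: Weitz–Scheffer (nucleophilic) epoxidation run as an asymmetric phase-transfer reaction, the type known for 2-alkyl-1,4-naphthoquinones and applied here to a benzoquinone. The ammonium cation carries tert-butylperoxide into toluene as a tight ion pair; the peroxide adds to C8, the hydrogen-bearing β-carbon of the C6 enone, and the C6/C7 enolate then attacks the proximal peroxide oxygen through C7 with loss of tert-butoxide, which regenerates the base. The oxirane is closed in a 3-exo-tet mode. C8 is set by the face on which the chiral cation delivers the peroxide; C7 is set in the ring closure, which for geometric reasons can only occur on the same face, so the cis fusion and both configurations follow from one catalyst-controlled event. The two C=C bonds of 1 are homotopic and its faces enantiotopic, so no site has to be selected and only the face matters. The step needs monoepoxidation and tolerance of base: 3 has lost the cross-conjugated quinone π-system and is a poorer acceptor than 1, only 1.05 equiv of 2 is used, and the hydroxide is substoichiometric and stays in the aqueous phase. The enantiomeric purity can be raised by crystallisation of 3, and any residual antipode becomes a separable diastereomer after union with enantiopure 21.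

Step 2
Reactants: 3 (1S,6R)-1,4-dimethyl-7-oxabicyclo[4.1.0]hept-3-ene-2,5-dione
Product: 4 (5S,6S)-5,6-dihydroxy-2,5-dimethylcyclohex-2-ene-1,4-dione
Conditions: HClO4 (5 mol%), THF/H2O 3:1, 0 °C; NaHCO3 quench; used crude
Reagents that add atoms: water, O
Why: Acid-catalysed epoxide hydration. Both oxirane carbons are α to a carbonyl, so neither develops cationic character and the reaction stays on the SN2 side, where water attacks the secondary C8 anti to the oxygen; inversion at C8 with the C7–O bond retained gives the trans-diol. Cold dilute acid and immediate use limit dehydration to the hydroxyquinone.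

Step 3
Reactants: 4 (5S,6S)-5,6-dihydroxy-2,5-dimethylcyclohex-2-ene-1,4-dione
Product: 5 (5S,6S)-2,5-dimethyl-5,6-bis[(triethylsilyl)oxy]cyclohex-2-ene-1,4-dione
Conditions: Et3SiOTf (2.5 equiv), 2,6-lutidine (4 equiv), CH2Cl2, −78 to −20 °C
Reagents that add atoms: triethylsilyl trifluoromethanesulfonate, CC[Si](CC)(CC)OS(=O)(=O)C(F)(F)F
Why: Silylation with a silyl triflate and a hindered pyridine, which also covers the tertiary α-hydroxy ketone. At low temperature this base should not enolise the C8a ketone, so the C8 centre and the C7 oxygen are not put at risk.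

Step 4
Reactants: 5 (5S,6S)-2,5-dimethyl-5,6-bis[(triethylsilyl)oxy]cyclohex-2-ene-1,4-dione
Product: 7 (5S,6S)-2,5-dimethyl-4-oxo-5,6-bis[(triethylsilyl)oxy]cyclohex-1-en-1-yl trifluoromethanesulfonate, via lithium enolate 6 (not isolated)
Conditions: LiBH(s-Bu)3 (1.05 equiv), THF, −78 °C; then N-(5-chloropyridin-2-yl)bis(trifluoromethanesulfonimide) (1.2 equiv), −78 to 0 °C
Reagents that add atoms: N-(5-chloropyridin-2-yl)-1,1,1-trifluoro-N-[(trifluoromethyl)sulfonyl]methanesulfonamide, O=S(=O)(N(c1ccc(Cl)cn1)S(=O)(=O)C(F)(F)F)C(F)(F)F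
Why: Conjugate reduction with a bulky trialkylborohydride, then O-triflation of the enolate. Hydride can only add to C5, the single unsubstituted alkene carbon of the enedione, and this gives the C4a=C8a enolate of the C8a carbonyl specifically, so the two carbonyl groups are distinguished by mechanism; the enolate carbon C4a has no β-leaving group. No stereocentre is formed.

Step 5
Reactants: 7 (5S,6S)-2,5-dimethyl-4-oxo-5,6-bis[(triethylsilyl)oxy]cyclohex-1-en-1-yl trifluoromethanesulfonate
Product: 8 (5S,6R)-2,5-dimethyl-4-oxo-5,6-bis[(triethylsilyl)oxy]cyclohex-1-ene-1-carbaldehyde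
Conditions: Pd(PPh3)4 (5 mol%), CO (1–3 atm), Bu3SnH (1.1 equiv, slow addition), LiCl (3 equiv), THF, 50 °C
Reagents that add atoms: carbon monoxide, [C-]#[O+]
Why: Palladium-catalysed reductive carbonylation (formylation) of an enol triflate: oxidative addition to zerovalent palladium, CO insertion and hydride transfer from tin. This puts C1 on C8a at the aldehyde level; 8 is the keto form of a vinylogous acid.

Step 6
Reactants: 8 (5S,6R)-2,5-dimethyl-4-oxo-5,6-bis[(triethylsilyl)oxy]cyclohex-1-ene-1-carbaldehyde
Product: 9 (4Z,5R,6S)-6-methyl-3-methylidene-1,5,6-tris[(triethylsilyl)oxy]-4-{[(triethylsilyl)oxy]methylidene}cyclohex-1-ene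
Conditions: Et3SiOTf (2.4 equiv), Et3N (4 equiv), CH2Cl2, −78 to 0 °C; used at once
Reagents that add atoms: triethylsilyl trifluoromethanesulfonate, CC[Si](CC)(CC)OS(=O)(=O)C(F)(F)F
Why: Twofold soft enolisation. The C6 ketone is silylated with loss of a C5 proton, then the formyl oxygen with loss of a proton from the C4 methyl group, the only acidic position left. The product holds the C4=C4a–C8a=C1 diene s-cis on the ring, with the C1 silyloxy group expected to point away from the methylidene.

Step 7
Reactants: 10 ethyl (S)-3-hydroxybutanoate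
Product: 12 ethyl (2S,3S)-3-hydroxy-2-methylbutanoate, via dilithium enolate 11 (not isolated)
Conditions: LiN(i-Pr)2 (2.1 equiv), THF, −50 to −20 °C; MeI, DMPU, −78 to 0 °C
Reagents that add atoms: iodomethane, CI
Why: Fráter–Seebach alkylation. The chelated dilithium alkoxide-enolate is methylated on the face opposite to the methyl group of the chelate ring, which gives the anti product and sets C13.

Step 8
Reactants: 12 ethyl (2S,3S)-3-hydroxy-2-methylbutanoate
Product: 13 ethyl (2S,3S)-2-methyl-3-[(triethylsilyl)oxy]butanoate
Conditions: Et3SiCl, imidazole, DMF, 0 °C to rt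
Reagents that add atoms: chlorotriethylsilane, CC[Si](Cl)(CC)CC
Why: Standard silyl ether formation. The triethylsilyl group is chosen so that all three hydroxyl groups are released together at the end by fluoride.

Step 9
Reactants: 13 ethyl (2S,3S)-2-methyl-3-[(triethylsilyl)oxy]butanoate
Product: 14 (2S,3S)-2-methyl-3-[(triethylsilyl)oxy]butanal
Conditions: i-Bu2AlH (1.1 equiv), CH2Cl2, −78 °C; MeOH, aq KNaC4H4O6 (potassium sodium tartrate)
Reagents that add atoms: none
Why: Partial reduction of the ester; the aluminium hemiacetal survives at −78 °C and gives the aldehyde on work-up. The aldehyde is used crude to avoid epimerisation at the α-carbon.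

Step 10
Reactants: 14 (2S,3S)-2-methyl-3-[(triethylsilyl)oxy]butanal; 15 2-(triphenylphosphoranylidene)propanal
Product: 16 (2E,4R,5S)-2,4-dimethyl-5-[(triethylsilyl)oxy]hex-2-enal
Conditions: 15 (1.3 equiv), toluene, 90 °C
Reagents that add atoms: 2-(triphenylphosphoranylidene)propanal (15), CC(C=O)=P(c1ccccc1)(c1ccccc1)c1ccccc1
Why: Wittig reaction with a formyl-stabilised ylide, which gives the (E)-2-methylenal directly. The product enal is less electrophilic than 14 and should not react further.

Step 11
Reactants: 16 (2E,4R,5S)-2,4-dimethyl-5-[(triethylsilyl)oxy]hex-2-enal; 17 ethyl 2-(triphenylphosphoranylidene)propanoate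
Product: 18 ethyl (2E,4E,6R,7S)-2,4,6-trimethyl-7-[(triethylsilyl)oxy]octa-2,4-dienoate
Conditions: 17 (1.5 equiv), toluene, 80 °C
Reagents that add atoms: ethyl 2-(triphenylphosphoranylidene)propanoate (17), CCOC(=O)C(C)=P(c1ccccc1)(c1ccccc1)c1ccccc1
Why: Wittig reaction with an ester-stabilised ylide; the usual E selectivity of stabilised ylides gives the (2E,4E)-dienoate.

Step 12
Reactants: 18 ethyl (2E,4E,6R,7S)-2,4,6-trimethyl-7-[(triethylsilyl)oxy]octa-2,4-dienoate
Product: 19 (2E,4E,6R,7S)-2,4,6-trimethyl-7-[(triethylsilyl)oxy]octa-2,4-dien-1-ol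
Conditions: i-Bu2AlH (2.2 equiv), CH2Cl2, −78 °C; aq KNaC4H4O6
Reagents that add atoms: none
Why: 1,2-Reduction of the conjugated ester to the allylic alcohol.

Step 13
Reactants: 19 (2E,4E,6R,7S)-2,4,6-trimethyl-7-[(triethylsilyl)oxy]octa-2,4-dien-1-ol; 2 tert-butyl hydroperoxide
Product: 20 {(2S,3S)-2-methyl-3-[(2E,4R,5S)-4-methyl-5-[(triethylsilyl)oxy]hex-2-en-2-yl]oxiran-2-yl}methanol
Conditions: Ti(Oi-Pr)4 (10 mol%), L-(+)-diethyl tartrate (12 mol%), 2 (2 equiv, anhydrous), 4 Å molecular sieves, CH2Cl2, −20 °C
Reagents that add atoms: tert-butyl hydroperoxide (2), CC(C)(C)OO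
Why: Sharpless asymmetric epoxidation. Only the alkene next to the hydroxymethyl group is bound to titanium and epoxidised; with L-(+)-tartrate the oxygen is delivered to the face that gives the (2S,3S)-epoxy alcohol, which sets C9 and C10.

Step 14
Reactants: 20 {(2S,3S)-2-methyl-3-[(2E,4R,5S)-4-methyl-5-[(triethylsilyl)oxy]hex-2-en-2-yl]oxiran-2-yl}methanol
Product: 21 (2R,3S)-2-methyl-3-[(2E,4R,5S)-4-methyl-5-[(triethylsilyl)oxy]hex-2-en-2-yl]oxirane-2-carbaldehyde
Conditions: Dess–Martin periodinane (1.2 equiv), NaHCO3, CH2Cl2, 0 °C to rt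
Reagents that add atoms: none
Why: Dess–Martin oxidation under bicarbonate buffer. The epoxy aldehyde has no α-hydrogen and cannot epimerise.

Step 15
Reactants: 9 (4Z,5R,6S)-6-methyl-3-methylidene-1,5,6-tris[(triethylsilyl)oxy]-4-{[(triethylsilyl)oxy]methylidene}cyclohex-1-ene; 21 (2R,3S)-2-methyl-3-[(2E,4R,5S)-4-methyl-5-[(triethylsilyl)oxy]hex-2-en-2-yl]oxirane-2-carbaldehyde
Product: 23 (7S,8R)-7-methyl-3-{(2S,3S)-2-methyl-3-[(2E,4R,5S)-4-methyl-5-[(triethylsilyl)oxy]hex-2-en-2-yl]oxiran-2-yl}-7,8-bis[(triethylsilyl)oxy]-3,4,7,8-tetrahydro-6H-isochromen-6-one (C3 epimers), via cycloadduct 22 (not isolated)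
Conditions: Eu(fod)3 (10 mol%; fod = 6,6,7,7,8,8,8-heptafluoro-2,2-dimethyl-3,5-octanedionate), CH2Cl2, rt; then pyridinium p-toluenesulfonate (5 mol%), −20 °C
Reagents that add atoms: none
Why: Hetero-Diels–Alder reaction of a 1-oxygenated diene with an aldehyde under mild lanthanide catalysis: the aldehyde oxygen bonds to C1 and the aldehyde carbon to C4, the terminus that receives electron density from both silyloxy groups. Mild acid then ionises the C1 silyl acetal and the silyl enol ether collapses to the C6 ketone, giving the cyclic vinylogous ester. The new C3 centre is formed as a mixture, which does not matter because C3 becomes sp2 in step 16.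

Step 16
Reactants: 23 (7S,8R)-7-methyl-3-{(2S,3S)-2-methyl-3-[(2E,4R,5S)-4-methyl-5-[(triethylsilyl)oxy]hex-2-en-2-yl]oxiran-2-yl}-7,8-bis[(triethylsilyl)oxy]-3,4,7,8-tetrahydro-6H-isochromen-6-one
Product: 25 (7S,8R)-7-methyl-3-{(2R,3S)-2-methyl-3-[(2E,4R,5S)-4-methyl-5-[(triethylsilyl)oxy]hex-2-en-2-yl]oxiran-2-yl}-7,8-bis[(triethylsilyl)oxy]-7,8-dihydro-6H-isochromen-6-one, via silyl dienol ether 24 (not isolated)
Conditions: Et3SiOTf (1.1 equiv), 2,6-di-tert-butyl-4-methylpyridine (2.5 equiv), CH2Cl2, −78 °C; then DDQ (1.2 equiv), −78 to −20 °C; aq NaHCO3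
Reagents that add atoms: none
Why: Soft enolisation of the vinylogous ester (O-silylation at C6, loss of a C4 proton) gives the 2H-pyran dienol ether; DDQ then abstracts the C3 hydride, which is allylic and α to O2, and the resulting silyloxy-substituted pyrylium ion loses the silyl group. This is the dienol ether to dienone dehydrogenation known from steroidal 3,5-dienol ethers. The hindered pyridine keeps the medium free of acid for the sake of the epoxide.

Step 17
Reactants: 25 (7S,8R)-7-methyl-3-{(2R,3S)-2-methyl-3-[(2E,4R,5S)-4-methyl-5-[(triethylsilyl)oxy]hex-2-en-2-yl]oxiran-2-yl}-7,8-bis[(triethylsilyl)oxy]-7,8-dihydro-6H-isochromen-6-one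
Product: 26 pestaphilone D, (7S,8R)-7,8-dihydroxy-3-{(2R,3S)-3-[(2E,4R,5S)-5-hydroxy-4-methylhex-2-en-2-yl]-2-methyloxiran-2-yl}-7-methyl-7,8-dihydro-6H-isochromen-6-one
Conditions: Bu4NF (4 equiv), AcOH (4 equiv), THF, 0 °C to rt
Reagents that add atoms: none
Why: Fluoride cleavage of the three triethylsilyl ethers. Acetic acid buffers the alkoxides, so neither retro-aldol cleavage of C7–C8 nor opening of the epoxide should be provoked.

## Compound list

1 | 2,5-dimethyl-1,4-benzoquinone | CC1=CC(=O)C(C)=CC1=O | starting material
2 | tert-butyl hydroperoxide | CC(C)(C)OO | starting material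
3 | (1S,6R)-1,4-dimethyl-7-oxabicyclo[4.1.0]hept-3-ene-2,5-dione | CC1=CC(=O)[C@@]2(C)O[C@H]2C1=O | intermediate
4 | (5S,6S)-5,6-dihydroxy-2,5-dimethylcyclohex-2-ene-1,4-dione | CC1=CC(=O)[C@@](C)(O)[C@H](O)C1=O | intermediate
5 | (5S,6S)-2,5-dimethyl-5,6-bis[(triethylsilyl)oxy]cyclohex-2-ene-1,4-dione | CC1=CC(=O)[C@@](C)(O[Si](CC)(CC)CC)[C@H](O[Si](CC)(CC)CC)C1=O | intermediate
6 | lithium (5S,6R)-2,5-dimethyl-4-oxo-5,6-bis[(triethylsilyl)oxy]cyclohex-1-en-1-olate | CC=1CC(=O)[C@@](C)(O[Si](CC)(CC)CC)[C@H](O[Si](CC)(CC)CC)C=1O[Li] | intermediate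
7 | (5S,6S)-2,5-dimethyl-4-oxo-5,6-bis[(triethylsilyl)oxy]cyclohex-1-en-1-yl trifluoromethanesulfonate | CC=1CC(=O)[C@@](C)(O[Si](CC)(CC)CC)[C@H](O[Si](CC)(CC)CC)C=1OS(=O)(=O)C(F)(F)F | intermediate
8 | (5S,6R)-2,5-dimethyl-4-oxo-5,6-bis[(triethylsilyl)oxy]cyclohex-1-ene-1-carbaldehyde | CC=1CC(=O)[C@@](C)(O[Si](CC)(CC)CC)[C@H](O[Si](CC)(CC)CC)C=1C=O | intermediate
9 | (4Z,5R,6S)-6-methyl-3-methylidene-1,5,6-tris[(triethylsilyl)oxy]-4-{[(triethylsilyl)oxy]methylidene}cyclohex-1-ene | C=C1C=C(O[Si](CC)(CC)CC)[C@@](C)(O[Si](CC)(CC)CC)[C@H](O[Si](CC)(CC)CC)/C1=C\O[Si](CC)(CC)CC | intermediate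
10 | ethyl (S)-3-hydroxybutanoate | CCOC(=O)C[C@H](C)O | starting material
11 | dilithium alkoxide-enolate of ethyl (S)-3-hydroxybutanoate | CCOC(O[Li])=C[C@H](C)O[Li] | intermediate
12 | ethyl (2S,3S)-3-hydroxy-2-methylbutanoate | CCOC(=O)[C@@H](C)[C@H](C)O | intermediate
13 | ethyl (2S,3S)-2-methyl-3-[(triethylsilyl)oxy]butanoate | CCOC(=O)[C@@H](C)[C@H](C)O[Si](CC)(CC)CC | intermediate
14 | (2S,3S)-2-methyl-3-[(triethylsilyl)oxy]butanal | O=C[C@@H](C)[C@H](C)O[Si](CC)(CC)CC | intermediate
15 | 2-(triphenylphosphoranylidene)propanal | CC(C=O)=P(c1ccccc1)(c1ccccc1)c1ccccc1 | starting material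
16 | (2E,4R,5S)-2,4-dimethyl-5-[(triethylsilyl)oxy]hex-2-enal | C/C(=C\[C@@H](C)[C@H](C)O[Si](CC)(CC)CC)C=O | intermediate
17 | ethyl 2-(triphenylphosphoranylidene)propanoate | CCOC(=O)C(C)=P(c1ccccc1)(c1ccccc1)c1ccccc1 | starting material
18 | ethyl (2E,4E,6R,7S)-2,4,6-trimethyl-7-[(triethylsilyl)oxy]octa-2,4-dienoate | C/C(=C\[C@@H](C)[C@H](C)O[Si](CC)(CC)CC)/C=C(\C)C(=O)OCC | intermediate
19 | (2E,4E,6R,7S)-2,4,6-trimethyl-7-[(triethylsilyl)oxy]octa-2,4-dien-1-ol | C/C(=C\[C@@H](C)[C@H](C)O[Si](CC)(CC)CC)/C=C(\C)CO | intermediate
20 | {(2S,3S)-2-methyl-3-[(2E,4R,5S)-4-methyl-5-[(triethylsilyl)oxy]hex-2-en-2-yl]oxiran-2-yl}methanol | C/C(=C\[C@@H](C)[C@H](C)O[Si](CC)(CC)CC)[C@@H]1O[C@@]1(C)CO | intermediate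
21 | (2R,3S)-2-methyl-3-[(2E,4R,5S)-4-methyl-5-[(triethylsilyl)oxy]hex-2-en-2-yl]oxirane-2-carbaldehyde | C/C(=C\[C@@H](C)[C@H](C)O[Si](CC)(CC)CC)[C@@H]1O[C@@]1(C)C=O | intermediate
22 | (7S,8R)-7-methyl-3-{(2S,3S)-2-methyl-3-[(2E,4R,5S)-4-methyl-5-[(triethylsilyl)oxy]hex-2-en-2-yl]oxiran-2-yl}-1,6,7,8-tetrakis[(triethylsilyl)oxy]-3,4,7,8-tetrahydro-1H-isochromene (C1 and C3 epimers) | C/C(=C\[C@@H](C)[C@H](C)O[Si](CC)(CC)CC)[C@@H]1O[C@@]1(C)C1CC=2C=C(O[Si](CC)(CC)CC)[C@@](C)(O[Si](CC)(CC)CC)[C@H](O[Si](CC)(CC)CC)C=2C(O[Si](CC)(CC)CC)O1 | intermediate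
23 | (7S,8R)-7-methyl-3-{(2S,3S)-2-methyl-3-[(2E,4R,5S)-4-methyl-5-[(triethylsilyl)oxy]hex-2-en-2-yl]oxiran-2-yl}-7,8-bis[(triethylsilyl)oxy]-3,4,7,8-tetrahydro-6H-isochromen-6-one (C3 epimers) | C/C(=C\[C@@H](C)[C@H](C)O[Si](CC)(CC)CC)[C@@H]1O[C@@]1(C)C1CC2=CC(=O)[C@@](C)(O[Si](CC)(CC)CC)[C@H](O[Si](CC)(CC)CC)C2=CO1 | intermediate
24 | (7S,8R)-7-methyl-3-{(2S,3S)-2-methyl-3-[(2E,4R,5S)-4-methyl-5-[(triethylsilyl)oxy]hex-2-en-2-yl]oxiran-2-yl}-6,7,8-tris[(triethylsilyl)oxy]-7,8-dihydro-3H-isochromene (C3 epimers) | C/C(=C\[C@@H](C)[C@H](C)O[Si](CC)(CC)CC)[C@@H]1O[C@@]1(C)C1C=C2C=C(O[Si](CC)(CC)CC)[C@@](C)(O[Si](CC)(CC)CC)[C@H](O[Si](CC)(CC)CC)C2=CO1 | intermediate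
25 | tris(triethylsilyl) pestaphilone D, (7S,8R)-7-methyl-3-{(2R,3S)-2-methyl-3-[(2E,4R,5S)-4-methyl-5-[(triethylsilyl)oxy]hex-2-en-2-yl]oxiran-2-yl}-7,8-bis[(triethylsilyl)oxy]-7,8-dihydro-6H-isochromen-6-one | C/C(=C\[C@@H](C)[C@H](C)O[Si](CC)(CC)CC)[C@@H]1O[C@@]1(C)C1=CC2=CC(=O)[C@@](C)(O[Si](CC)(CC)CC)[C@H](O[Si](CC)(CC)CC)C2=CO1 | intermediate
26 | pestaphilone D | C/C(=C\[C@@H](C)[C@H](C)O)[C@@H]1O[C@@]1(C)C1=CC2=CC(=O)[C@@](C)(O)[C@H](O)C2=CO1 | target

## Step count and least certain steps

Total: 17 steps. Longest linear sequence: 11 steps (10 through steps 7–14, then steps 15–17). The ring B branch is 9 steps (steps 1–6, then 15–17).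

**Step 1 (key step).** The ion pair may discriminate poorly between the faces of a small, flat quinone; 3 may be epoxidised a second time; 1 may decompose under base. Fallback, from 1 back to 3: racemic Weitz–Scheffer epoxidation of 1 with aqueous hydrogen peroxide and NaHCO3 in ethanol/water at 0 °C gives the racemic epoxide F1. The enantiomers are then separated by preparative chromatography on a chiral stationary phase, which gives 3.

**Step 2.** Water may attack at C7 instead of C8; this gives the antipode of 4 and erodes the enantiomeric purity. Acid-catalysed enolisation at C8 with loss of the C7 hydroxyl (dehydration to the hydroxyquinone) is the other risk. Fallback, from 3 back to 4: the epoxide is opened under SN2 conditions with tetrabutylammonium acetate and acetic acid in acetonitrile at room temperature. The carboxylate cannot substitute at the tertiary C7, and the product is (1S,6S)-6-hydroxy-3,6-dimethyl-2,5-dioxocyclohex-3-en-1-yl acetate F2. The acetate is then hydrolysed at neutral pH with Candida antarctica lipase B in phosphate buffer/tert-butyl methyl ether, which gives 4.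

**Step 4.** Hydride may add 1,2 to a carbonyl instead of to C5, or proton transfer in enolate 6 before triflation may scramble the regiochemistry and lead to β-elimination of silanolate. Fallback, from 5 back to 23, bypassing steps 4–6:
- Wittig methoxymethylenation of 5 with the ylide from (methoxymethyl)triphenylphosphonium chloride and KN(SiMe3)2 in THF at −78 °C. C8a is expected to react because C6 is flanked by the quaternary C7. The product is (5R,6S)-4-(methoxymethylidene)-3,6-dimethyl-5,6-bis[(triethylsilyl)oxy]cyclohex-2-en-1-one F3.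
- Soft enolisation with Et3SiOTf/Et3N as in step 6 gives the methoxy triene F4.
- Cycloaddition with 21 under the conditions of step 15 gives the 1-methoxy cycloadduct F5, which collapses with pyridinium p-toluenesulfonate to 23.

**Step 15.** The cycloaddition with the α-quaternary aldehyde may be slow. Ionisation of the allylic C8 silyl ether of 9 by the Lewis acid, or Mukaiyama aldol addition through C5, could then compete. Fallback, from 8 back to 23: 8 is deprotonated twice with LiN(i-Pr)2 (2.1 equiv) in THF at −78 °C, and the dianion of the vinylogous acid adds through C4, its most basic carbon, to 21. This gives the open-chain hydroxy aldehyde F6. With pyridinium p-toluenesulfonate F6 cyclises through its C3 hydroxyl onto C1 with loss of water (vinylogous esterification), which gives 23.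

**Step 16.** The silyl triflate may ionise the vinyl epoxide, 24 may undergo electrocyclic ring opening to the dienal before it is oxidised, or hydride may be abstracted at C8 instead of C3. Fallback, from 23 back to 25: 23 is dehydrogenated directly with o-iodoxybenzoic acid as its 4-methoxypyridine N-oxide complex in DMSO at room temperature. This is the enone to dienone dehydrogenation that runs through the dienol and needs neither a silyl triflate nor a hydride acceptor. It makes no new compound.

## Further compounds

F1 | step 1 | racemic 1,4-dimethyl-7-oxabicyclo[4.1.0]hept-3-ene-2,5-dione | CC1=CC(=O)C2(C)OC2C1=O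
F2 | step 2 | (1S,6S)-6-hydroxy-3,6-dimethyl-2,5-dioxocyclohex-3-en-1-yl acetate | CC1=CC(=O)[C@@](C)(O)[C@H](OC(C)=O)C1=O
F3 | step 4 | (5R,6S)-4-(methoxymethylidene)-3,6-dimethyl-5,6-bis[(triethylsilyl)oxy]cyclohex-2-en-1-one | CC1=CC(=O)[C@@](C)(O[Si](CC)(CC)CC)[C@H](O[Si](CC)(CC)CC)C1=COC
F4 | step 4 | (5R,6S)-4-(methoxymethylidene)-6-methyl-3-methylidene-1,5,6-tris[(triethylsilyl)oxy]cyclohex-1-ene | C=C1C=C(O[Si](CC)(CC)CC)[C@@](C)(O[Si](CC)(CC)CC)[C@H](O[Si](CC)(CC)CC)C1=COC
F5 | step 4 | (7S,8R)-1-methoxy-7-methyl-3-{(2S,3S)-2-methyl-3-[(2E,4R,5S)-4-methyl-5-[(triethylsilyl)oxy]hex-2-en-2-yl]oxiran-2-yl}-6,7,8-tris[(triethylsilyl)oxy]-3,4,7,8-tetrahydro-1H-isochromene (C1 and C3 epimers) | C/C(=C\[C@@H](C)[C@H](C)O[Si](CC)(CC)CC)[C@@H]1O[C@@]1(C)C1CC=2C=C(O[Si](CC)(CC)CC)[C@@](C)(O[Si](CC)(CC)CC)[C@H](O[Si](CC)(CC)CC)C=2C(OC)O1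
F6 | step 15 | (5S,6R)-2-{2-hydroxy-2-[(2S,3S)-2-methyl-3-[(2E,4R,5S)-4-methyl-5-[(triethylsilyl)oxy]hex-2-en-2-yl]oxiran-2-yl]ethyl}-5-methyl-4-oxo-5,6-bis[(triethylsilyl)oxy]cyclohex-1-ene-1-carbaldehyde (carbinol epimers) | C/C(=C\[C@@H](C)[C@H](C)O[Si](CC)(CC)CC)[C@@H]1O[C@@]1(C)C(O)CC=1CC(=O)[C@@](C)(O[Si](CC)(CC)CC)[C@H](O[Si](CC)(CC)CC)C=1C=O
F0 | step 16 | none | none
A1 | alternative 1 | (2S,4Z)-4-[3-iodo-6-{(2R,3S)-2-methyl-3-[(2E,4R,5S)-4-methyl-5-[(triethylsilyl)oxy]hex-2-en-2-yl]oxiran-2-yl}-4H-pyran-4-ylidene]-2-methyl-3-oxo-2-[(triethylsilyl)oxy]butanal | C/C(=C\[C@@H](C)[C@H](C)O[Si](CC)(CC)CC)[C@@H]1O[C@@]1(C)C1=C/C(=C/C(=O)[C@@](C)(O[Si](CC)(CC)CC)C=O)C(I)=CO1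
A2 | alternative 1 | pestaphilone D bis(triethylsilyl) ether with free C8 hydroxyl (silyl on the C7 and side-chain oxygens) | C/C(=C\[C@@H](C)[C@H](C)O[Si](CC)(CC)CC)[C@@H]1O[C@@]1(C)C1=CC2=CC(=O)[C@@](C)(O[Si](CC)(CC)CC)[C@H](O)C2=CO1
A3 | alternative 2 | enol ester of the C8a-formyl ring B unit, {2-methyl-4-oxo-5,6-bis[(triethylsilyl)oxy]-5-methylcyclohex-2-en-1-ylidene}methyl 2-methyl-3-[(2E,4R,5S)-4-methyl-5-[(triethylsilyl)oxy]hex-2-en-2-yl]oxirane-2-carboxylate, configured as in 26 | C/C(=C\[C@@H](C)[C@H](C)O[Si](CC)(CC)CC)[C@@H]1O[C@@]1(C)C(=O)OC=C1C(C)=CC(=O)[C@@](C)(O[Si](CC)(CC)CC)[C@@H]1O[Si](CC)(CC)CC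
A4 | alternative 2 | tris(triethylsilyl) pestaphilone D (identical with 25) | C/C(=C\[C@@H](C)[C@H](C)O[Si](CC)(CC)CC)[C@@H]1O[C@@]1(C)C1=CC2=CC(=O)[C@@](C)(O[Si](CC)(CC)CC)[C@H](O[Si](CC)(CC)CC)C2=CO1
A5 | alternative 3 | (2Z)-2-[6-{(2R,3S)-2-methyl-3-[(2E,4R,5S)-4-methyl-5-[(triethylsilyl)oxy]hex-2-en-2-yl]oxiran-2-yl}-3-{2-oxo-1-[(triethylsilyl)oxy]propyl}-4H-pyran-4-ylidene]acetaldehyde (C8 epimers) | C/C(=C\[C@@H](C)[C@H](C)O[Si](CC)(CC)CC)[C@@H]1O[C@@]1(C)C1=C/C(=C/C=O)C(C(O[Si](CC)(CC)CC)C(C)=O)=CO1
A6 | alternative 3 | pestaphilone D bis(triethylsilyl) ether with free C7 hydroxyl (silyl on the C8 and side-chain oxygens) | C/C(=C\[C@@H](C)[C@H](C)O[Si](CC)(CC)CC)[C@@H]1O[C@@]1(C)C1=CC2=CC(=O)[C@@](C)(O)[C@H](O[Si](CC)(CC)CC)C2=CO1
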